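**Compound numbering used throughout**

1 – 1-(3,4,5-trimethoxyphenyl)propan-1-one (starting material)
2 – rac-2-bromo-1-(3,4,5-trimethoxyphenyl)propan-1-one
3 – 4-hydroxy-3-iodo-5-methoxybenzaldehyde, 5-iodovanillin (starting material)
4 – racemic α-aryloxy keto aldehyde
5 – racemic keto alcohol (formed and consumed in step 3)
6 – (1S,2S) open-chain diol
7 – (2S,3S)-benzodioxane methanol
8 – (2S,3S)-benzodioxane aldehyde
9 – target

Assumption: 1, 3 and (triphenylphosphoranylidene)acetaldehyde are taken as commercial; ring atoms are numbered as in the IUPAC name of 9 (O1–C2(CH3)–C3(aryl)–O4, side chain at C6, OMe at C8), and "later C2/C3" refers to these atoms in open-chain precursors.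

## Analysis of the target

Compound 9 is a 1,4-benzodioxane neolignan: a 2,3-dihydro-1,4-benzodioxine with a methyl group at C2 (bonded to O1) and a 3,4,5-trimethoxyphenyl group at C3 (bonded to O4). The fused benzene ring carries OMe at C8 and an (E)-prop-2-enal chain at C6. C2 and C3 are the only stereocentres, both S, with methyl and aryl trans (diequatorial), which is also the more stable relative configuration. The two ring oxygens are not equivalent: O1, para to the C6 chain and next to C8–OMe, carries the CH(CH3) carbon, while O4, meta to the chain, carries the benzylic carbon. C3 is a benzylic aryl ether and can ionise under acid. C2–H is inert in 9, but once C3 is a ketone and the ring is open at O4–C4a, C2–H lies between an aryl ketone and an aryloxy oxygen and becomes configurationally labile; this latent lability of C2 next to C3 is the feature the route exploits. The enal is sensitive to hydride, base and nucleophiles, so it must come late. The difficulty is absolute control of two adjacent C–O stereocentres that have no nearby functional handle, together with the regiochemistry of O1 and O4, in few steps.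

## Retrosynthetic reasoning

**9 ⇒ 8.** The C=C bond of the propenal chain at C6 is cut first. The enal would not survive hydride transfer, carbonate base at high temperature or copper, so it is added last by a two-carbon olefination of aldehyde 8. All earlier steps then work on a robust arene.

**8 ⇒ 7.** The C6 carbon is traced back to the alcohol level. The key reduction reduces an aromatic aldehyde anyway, and accepting this replaces a protect/deprotect pair by one re-oxidation. A CH2OH-substituted ring is also not activated for aryl migration (Smiles type) during ring closure.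

**7 ⇒ 6.** The dioxane ring is opened at the aryl–oxygen bond O4–C4a, not at C3–O4. Closure at C3–O4 would be an SN1 or SN2 event at the benzylic stereocentre. Closure at O4–C4a makes a bond to an sp2 carbon and leaves C2 and C3 untouched. The trans ring of 7 must therefore come, with retention, from the threo (1S,2S) alcohol 6, which carries iodine at the future C4a for a copper-catalysed intramolecular O-arylation.

**6 ⇒ 4 (through 5).** This is the key disconnection: the C3–H bond, formed by hydride addition to a ketone. In 4 the later C2 is α to the aryl ketone and bears the aryloxy group, so its two enantiomers interconvert through the enol. A chiral hydride catalyst should fix C3 by catalyst control and select C2 by matching, while the unmatched enantiomer is fed back through the enol. Both stereocentres are thus set as a group from a racemate that holds no stereochemical information.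

**4 ⇒ 2 + 3.** The O1–C2 bond is cut as an SN2 etherification. Phenol 3 has a single OH, para to the formyl group and between I and OMe. This fixes in one stroke that O1 is para to the side chain, that OMe sits at C8, and that the iodine marks C4a. A free catechol would require a regioselective alkylation instead.

**2 ⇒ 1.** The C–Br bond is cut; α-bromination of ketone 1 gives the racemic electrophile 2.

## Alternatives that were turned down

**Alternative 1:** (textbook) Cut C3–O4 last and take C2 from the chiral pool. A lactate ester is coupled by Mitsunobu reaction to a mono-protected, aldehyde-masked catechol; aryl-metal addition and deprotection give the phenol diol A1. The forward key step is acid-mediated closure of A1 through the C3 benzylic cation to give 8.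
- It needs stoichiometric chirality, a second phenolic OH that must be differentiated and protected, and an aldehyde mask.
- An enolisable α-aryloxy carbonyl stereocentre has to be carried through organometallic steps.
- The C3 cation can lose the C2 proton (E1) and so erode C2, and trans is obtained only as far as thermodynamics allows.
- The step count is at least eight.

**Alternative 2:** (biomimetic) Cut O1–C2 and O4–C3 at once. The forward key step is an inverse-demand hetero-Diels–Alder reaction of o-quinone A2, generated in situ from its catechol, with the propenylarene A3, giving 9 directly with trans inherited from the E alkene. This is the shortest route on paper.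
- Both partners are flat and achiral, with no donor or acceptor group near the reacting atoms for a chiral catalyst to hold, so absolute control cannot be defended.
- Regiochemistry rests on a small electronic difference between the two quinone oxygens: the methoxy group favours the wanted mode, the acceptor chain para to the future O1 opposes it.
- A2 can also react as a carbodiene or dimerise.

**Alternative 3:** Keep the heterocycle and cut the two C–H bonds at C2 and C3. The forward key step is asymmetric hydrogenation of the benzodioxine A4, which by syn addition gives the cis compound A5; acid epimerisation at C3 would then give 8.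
- C2=C3 is a tetrasubstituted, electron-rich enol ether without a coordinating group, a poor substrate class for enantioselective hydrogenation.
- The wanted trans isomer is reached only through the C3 cation, with the same E1 risk to C2 as in Alternative 1.
- A4 needs a free catechol, a regioselective alkylation and a dehydration, so no step is saved.

Key step: step 3

## Route

Step 1
Reactants: 1 1-(3,4,5-trimethoxyphenyl)propan-1-one
Product: 2 rac-2-bromo-1-(3,4,5-trimethoxyphenyl)propan-1-one
Conditions: CuBr2 (2.1 equiv), EtOAc/CHCl3, reflux
Reagents that add atoms: copper(II) bromide, Br[Cu]Br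
Why: α-Bromination of an aryl alkyl ketone through its enol; copper(II) bromide should brominate the enol and not the electron-rich ring. The new C–Br centre is racemic, which is what the later dynamic step needs.

Step 2
Reactants: 2 rac-2-bromo-1-(3,4,5-trimethoxyphenyl)propan-1-one; 3 4-hydroxy-3-iodo-5-methoxybenzaldehyde
Product: 4 rac-3-iodo-5-methoxy-4-{[1-oxo-1-(3,4,5-trimethoxyphenyl)propan-2-yl]oxy}benzaldehyde
Conditions: K2CO3, DMF, 50 °C
Reagents that add atoms: none
Why: Williamson etherification; the adjacent carbonyl accelerates SN2 at the secondary bromide. Since 3 has one phenolic OH, para to CHO and between I and OMe, the O1–C2 bond, the para relation of O1 to the side chain and the iodine at the later C4a are fixed together.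

Step 3
Reactants: 4 rac-3-iodo-5-methoxy-4-{[1-oxo-1-(3,4,5-trimethoxyphenyl)propan-2-yl]oxy}benzaldehyde
Product: 6 (1S,2S)-2-[4-(hydroxymethyl)-2-iodo-6-methoxyphenoxy]-1-(3,4,5-trimethoxyphenyl)propan-1-ol, via racemic keto alcohol 5 (not isolated)
Conditions: RuCl[(R,R)-TsDPEN](p-cymene) (2 mol %), HCO2H (5 equiv), Et3N (7 equiv), DMF, 40 °C
Reagents that add atoms: none
Why: This is a Noyori–Ikariya asymmetric transfer hydrogenation run as a dynamic kinetic resolution: Ru–H and N–H are delivered to C=O in a concerted outer-sphere transition state, and formate regenerates the hydride irreversibly with loss of CO2. The unhindered aldehyde should be reduced first to give 5, then the α-branched ketone. The closest known reaction type is the dynamic transfer hydrogenation of configurationally labile α-oxygenated aryl ketones (benzoin-type ketones to threo diols, α-alkoxy β-keto esters to syn products). No ring is closed here; the step sets both stereocentres of the later dioxane ring on the open chain. C1 of 6 (later C3) is under catalyst control: with the (R,R) ligand the aryl group lies under the η6-arene and hydride should add to the face that gives 1S, as for other α-heteroatom aryl ketones. C2 of 6 (later C2) is set dynamically: in a polar Felkin–Anh arrangement (C–OAr anti to the incoming hydride, H on its path) the (2S) enantiomer of 5 is the matched one and should give the threo alcohol, while Et3N returns the unmatched enantiomer through the enol. The step needs racemisation to outrun reduction of the unmatched enantiomer, and the substrate secures this because C2–H is α to an aryl ketone and to an electron-poor aryloxy oxygen while the branched ketone is reduced slowly. Aryl iodide and ethers are inert, and any leakage to the erythro diastereomer leads later to a separable cis isomer, not to the enantiomer.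

Step 4
Reactants: 6 (1S,2S)-2-[4-(hydroxymethyl)-2-iodo-6-methoxyphenoxy]-1-(3,4,5-trimethoxyphenyl)propan-1-ol
Product: 7 [(2S,3S)-8-methoxy-2-methyl-3-(3,4,5-trimethoxyphenyl)-2,3-dihydro-1,4-benzodioxin-6-yl]methanol
Conditions: CuI (10 mol %), 3,4,7,8-tetramethyl-1,10-phenanthroline (20 mol %), Cs2CO3, toluene (0.02 M), 110 °C
Reagents that add atoms: none
Why: Ullmann-type copper-catalysed intramolecular C–O coupling of the secondary alcohol with the ortho aryl iodide closes the six-membered ring at O4–C4a. No bond at C2 or C3 is made or broken, so the threo (1S,2S) chain should pass with retention into the trans (2S,3S) ring. Dilution favours ring closure over intermolecular coupling of the primary OH, and the CH2OH-substituted ring is not activated for Smiles migration.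

Step 5
Reactants: 7 [(2S,3S)-8-methoxy-2-methyl-3-(3,4,5-trimethoxyphenyl)-2,3-dihydro-1,4-benzodioxin-6-yl]methanol
Product: 8 (2S,3S)-8-methoxy-2-methyl-3-(3,4,5-trimethoxyphenyl)-2,3-dihydro-1,4-benzodioxine-6-carbaldehyde
Conditions: MnO2 (activated, excess), CH2Cl2, rt
Reagents that add atoms: none
Why: Manganese dioxide oxidises the primary benzylic alcohol to the aldehyde and stops there. The benzylic ether C3–H and both stereocentres should be untouched under these neutral conditions.

Step 6
Reactants: 8 (2S,3S)-8-methoxy-2-methyl-3-(3,4,5-trimethoxyphenyl)-2,3-dihydro-1,4-benzodioxine-6-carbaldehyde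
Product: 9 (2E)-3-[(2S,3S)-8-methoxy-2-methyl-3-(3,4,5-trimethoxyphenyl)-2,3-dihydro-1,4-benzodioxin-6-yl]prop-2-enal
Conditions: Ph3P=CHCHO (1.3 equiv), toluene, 90 °C
Reagents that add atoms: (triphenylphosphoranylidene)acetaldehyde, O=CC=P(c1ccccc1)(c1ccccc1)c1ccccc1
Why: Wittig olefination with a stabilised ylide should give the (E)-enal. The aryl aldehyde is more electrophilic than the product enal, which limits a second homologation, and the neutral conditions leave C2 and C3 alone.

## Compound list

1 | 1-(3,4,5-trimethoxyphenyl)propan-1-one | CCC(=O)c1cc(OC)c(OC)c(OC)c1 | starting material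
2 | rac-2-bromo-1-(3,4,5-trimethoxyphenyl)propan-1-one | CC(Br)C(=O)c1cc(OC)c(OC)c(OC)c1 | intermediate
3 | 4-hydroxy-3-iodo-5-methoxybenzaldehyde (5-iodovanillin) | COc1cc(C=O)cc(I)c1O | starting material
4 | rac-3-iodo-5-methoxy-4-{[1-oxo-1-(3,4,5-trimethoxyphenyl)propan-2-yl]oxy}benzaldehyde | COc1cc(C=O)cc(I)c1OC(C)C(=O)c1cc(OC)c(OC)c(OC)c1 | intermediate
5 | rac-2-[4-(hydroxymethyl)-2-iodo-6-methoxyphenoxy]-1-(3,4,5-trimethoxyphenyl)propan-1-one | COc1cc(CO)cc(I)c1OC(C)C(=O)c1cc(OC)c(OC)c(OC)c1 | intermediate (not isolated)
6 | (1S,2S)-2-[4-(hydroxymethyl)-2-iodo-6-methoxyphenoxy]-1-(3,4,5-trimethoxyphenyl)propan-1-ol | COc1cc([C@H](O)[C@H](C)Oc2c(I)cc(CO)cc2OC)cc(OC)c1OC | intermediate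
7 | [(2S,3S)-8-methoxy-2-methyl-3-(3,4,5-trimethoxyphenyl)-2,3-dihydro-1,4-benzodioxin-6-yl]methanol | COc1cc([C@@H]2Oc3cc(CO)cc(OC)c3O[C@H]2C)cc(OC)c1OC | intermediate
8 | (2S,3S)-8-methoxy-2-methyl-3-(3,4,5-trimethoxyphenyl)-2,3-dihydro-1,4-benzodioxine-6-carbaldehyde | COc1cc([C@@H]2Oc3cc(C=O)cc(OC)c3O[C@H]2C)cc(OC)c1OC | intermediate
9 | (2E)-3-[(2S,3S)-8-methoxy-2-methyl-3-(3,4,5-trimethoxyphenyl)-2,3-dihydro-1,4-benzodioxin-6-yl]prop-2-enal | COc1cc([C@@H]2Oc3cc(/C=C/C=O)cc(OC)c3O[C@H]2C)cc(OC)c1OC | target

## Step count and least certain steps

Total step count: 6. Longest linear sequence: 6 (1 → 2 → 4 → 6 → 7 → 8 → 9).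

**Step 3 (key step).** Two processes may fail. Enolisation at C2 may be too slow under the reduction conditions, so that the unmatched enantiomer is reduced before it is returned. The Felkin–Anh discrimination between the two enantiomers of 5 may also be weaker than expected. Either way the erythro diastereomer accumulates and diastereoselectivity drops; the enantiomeric purity is not affected, because the erythro chain leads to a cis ring. More amine or a stronger amidine base would be the first adjustment.

The fallback takes C2 from the chiral pool and lets C3 follow by equilibration. It sets out from 3 and returns at 8.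
- Phenol 3 is converted with ethylene glycol and TsOH into the acetal 4-(1,3-dioxolan-2-yl)-2-iodo-6-methoxyphenol F1.
- Mitsunobu etherification of F1 with methyl (R)-lactate (PPh3, DIAD) proceeds with inversion to methyl (2S)-2-[4-(1,3-dioxolan-2-yl)-2-iodo-6-methoxyphenoxy]propanoate F2.
- DIBAL at −78 °C gives (2S)-2-[4-(1,3-dioxolan-2-yl)-2-iodo-6-methoxyphenoxy]propanal F3, which is used at once.
- Addition of commercial 3,4,5-trimethoxyphenylmagnesium bromide at −78 °C gives (2S)-2-[4-(1,3-dioxolan-2-yl)-2-iodo-6-methoxyphenoxy]-1-(3,4,5-trimethoxyphenyl)propan-1-ol F4 as a mixture of carbinol epimers.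
- Copper-catalysed closure as in step 4 gives (2S)-6-(1,3-dioxolan-2-yl)-8-methoxy-2-methyl-3-(3,4,5-trimethoxyphenyl)-2,3-dihydro-1,4-benzodioxine F5 as a mixture of C3 epimers.
- Trifluoroacetic acid in wet CH2Cl2 at low temperature should hydrolyse the acetal and equilibrate C3 through the benzylic cation to the more stable trans isomer, giving 8.

**Step 4.** Oxidative addition at the hindered aryl iodide, flanked by the branched alkoxy group, may be slow. Intermolecular O-arylation by the primary benzylic OH (oligomers) or protodeiodination can then take over.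

The fallback replaces metal-catalysed coupling by nucleophilic aromatic substitution. It sets out from 2 and returns at 7.
- Bromide 2 is alkylated with commercial 3-fluoro-4-hydroxy-5-methoxybenzaldehyde as in step 2 to give rac-3-fluoro-5-methoxy-4-{[1-oxo-1-(3,4,5-trimethoxyphenyl)propan-2-yl]oxy}benzaldehyde F6.
- Dynamic transfer hydrogenation as in step 3 passes through rac-2-[2-fluoro-4-(hydroxymethyl)-6-methoxyphenoxy]-1-(3,4,5-trimethoxyphenyl)propan-1-one F7, which is not isolated, to (1S,2S)-2-[2-fluoro-4-(hydroxymethyl)-6-methoxyphenoxy]-1-(3,4,5-trimethoxyphenyl)propan-1-ol F8.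
- KHMDS in DMF at 80–100 °C should close the ring by intramolecular displacement of fluoride by the C1 alkoxide, again with retention at both stereocentres, to give 7.

**Step 6.** The product enal can react with a second equivalent of ylide (over-homologation to the dienal), and the electron-rich aldehyde may react slowly so that forcing conditions make this worse.

The fallback builds the chain at the ester level. It sets out from 8 and returns at 9.
- Horner–Wadsworth–Emmons reaction of 8 with triethyl phosphonoacetate and NaH gives ethyl (2E)-3-[(2S,3S)-8-methoxy-2-methyl-3-(3,4,5-trimethoxyphenyl)-2,3-dihydro-1,4-benzodioxin-6-yl]prop-2-enoate F9.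
- DIBAL at −78 °C gives (2E)-3-[(2S,3S)-8-methoxy-2-methyl-3-(3,4,5-trimethoxyphenyl)-2,3-dihydro-1,4-benzodioxin-6-yl]prop-2-en-1-ol F10.
- MnO2 in CH2Cl2 oxidises the allylic alcohol to 9.

## Further compounds

F1 | step 3 | 4-(1,3-dioxolan-2-yl)-2-iodo-6-methoxyphenol | COc1cc(C2OCCO2)cc(I)c1O
F2 | step 3 | methyl (2S)-2-[4-(1,3-dioxolan-2-yl)-2-iodo-6-methoxyphenoxy]propanoate | COC(=O)[C@H](C)Oc1c(I)cc(C2OCCO2)cc1OC
F3 | step 3 | (2S)-2-[4-(1,3-dioxolan-2-yl)-2-iodo-6-methoxyphenoxy]propanal | O=C[C@H](C)Oc1c(I)cc(C2OCCO2)cc1OC
F4 | step 3 | (2S)-2-[4-(1,3-dioxolan-2-yl)-2-iodo-6-methoxyphenoxy]-1-(3,4,5-trimethoxyphenyl)propan-1-ol (both C1 epimers) | COc1cc(C(O)[C@H](C)Oc2c(I)cc(C3OCCO3)cc2OC)cc(OC)c1OC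
F5 | step 3 | (2S)-6-(1,3-dioxolan-2-yl)-8-methoxy-2-methyl-3-(3,4,5-trimethoxyphenyl)-2,3-dihydro-1,4-benzodioxine (both C3 epimers) | COc1cc(C2Oc3cc(C4OCCO4)cc(OC)c3O[C@H]2C)cc(OC)c1OC
F6 | step 4 | rac-3-fluoro-5-methoxy-4-{[1-oxo-1-(3,4,5-trimethoxyphenyl)propan-2-yl]oxy}benzaldehyde | COc1cc(C=O)cc(F)c1OC(C)C(=O)c1cc(OC)c(OC)c(OC)c1
F7 | step 4 | rac-2-[2-fluoro-4-(hydroxymethyl)-6-methoxyphenoxy]-1-(3,4,5-trimethoxyphenyl)propan-1-one | COc1cc(CO)cc(F)c1OC(C)C(=O)c1cc(OC)c(OC)c(OC)c1
F8 | step 4 | (1S,2S)-2-[2-fluoro-4-(hydroxymethyl)-6-methoxyphenoxy]-1-(3,4,5-trimethoxyphenyl)propan-1-ol | COc1cc([C@H](O)[C@H](C)Oc2c(F)cc(CO)cc2OC)cc(OC)c1OC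
F9 | step 6 | ethyl (2E)-3-[(2S,3S)-8-methoxy-2-methyl-3-(3,4,5-trimethoxyphenyl)-2,3-dihydro-1,4-benzodioxin-6-yl]prop-2-enoate | COc1cc([C@@H]2Oc3cc(/C=C/C(=O)OCC)cc(OC)c3O[C@H]2C)cc(OC)c1OC
F10 | step 6 | (2E)-3-[(2S,3S)-8-methoxy-2-methyl-3-(3,4,5-trimethoxyphenyl)-2,3-dihydro-1,4-benzodioxin-6-yl]prop-2-en-1-ol | COc1cc([C@@H]2Oc3cc(/C=C/CO)cc(OC)c3O[C@H]2C)cc(OC)c1OC
A1 | alternative 1 | 3-hydroxy-4-{[(2S)-1-hydroxy-1-(3,4,5-trimethoxyphenyl)propan-2-yl]oxy}-5-methoxybenzaldehyde (both carbinol epimers) | COc1cc(C(O)[C@H](C)Oc2c(O)cc(C=O)cc2OC)cc(OC)c1OC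
A2 | alternative 2 | (2E)-3-(5-methoxy-3,4-dioxocyclohexa-1,5-dien-1-yl)prop-2-enal | COC1=CC(/C=C/C=O)=CC(=O)C1=O
A3 | alternative 2 | 1,2,3-trimethoxy-5-[(1E)-prop-1-en-1-yl]benzene | C/C=C/c1cc(OC)c(OC)c(OC)c1
A4 | alternative 3 | 8-methoxy-2-methyl-3-(3,4,5-trimethoxyphenyl)-1,4-benzodioxine-6-carbaldehyde | COc1cc(C2=C(C)Oc3c(OC)cc(C=O)cc3O2)cc(OC)c1OC
A5 | alternative 3 | (2S,3R)-8-methoxy-2-methyl-3-(3,4,5-trimethoxyphenyl)-2,3-dihydro-1,4-benzodioxine-6-carbaldehyde (cis) | COc1cc([C@H]2Oc3cc(C=O)cc(OC)c3O[C@H]2C)cc(OC)c1OC
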